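The synthesis rests on cutting the C5–C6 bond of the cyclohexane-1,3-dione ring (C1 enol carbon, C2 acyl-bearing carbon, C3 ketone, C4 carbinol, C5 and C6 the two CH2 groups). The ring segment O=C1–C6H2–C5H2–C4H(OH) is a γ-hydroxy ketone, the retron of an enolate–epoxide opening. The target is an isomer of an open-chain glycidoyl triketone. In one operation, base converts the acetyl CH3 (C6) into the terminal carbon of a dianion that opens the strained oxirane at its CH2 (C5). The carbocycle closes and the C4 hydroxyl appears with the purchased S configuration, without protecting groups or loss of atoms. The precursor is 2-acetyl-1-[(2S)-oxiran-2-yl]icosane-1,3-dione.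

Key step: step 4

Assumption: the β-tricarbonyl compounds are drawn as one enol tautomer with unspecified enol geometry, because tautomers and enol geometries interconvert freely. Only C4 carries stereochemical information.

Step 1
Reactants: 1 pentane-2,4-dione (acetylacetone); 2 1-bromohexadecane
Product: 4 henicosane-2,4-dione, via dilithium acetylacetone dianion 3 (not isolated)
Conditions: LiN(iPr)2 (2.1 equiv), THF, 0 °C; then 2, 0 °C to rt; 1 M HCl work-up
Reagents that add atoms: none
Why: γ-Alkylation of a 1,3-dicarbonyl dianion: the terminal carbanion of 3 is far more nucleophilic than the delocalised central carbon, so the primary bromide should be displaced (SN2) at the CH3 terminus only, and no stereocenter arises.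

Step 2
Reactants: 5 methyl (2S)-oxirane-2-carboxylate (methyl (S)-glycidate)
Product: 6 potassium (2S)-oxirane-2-carboxylate
Conditions: KOH (1.0 equiv), EtOH, 0 °C; Et2O, filter, dry in vacuo
Reagents that add atoms: potassium hydroxide, [K+].[OH-]
Why: Ester saponification (acyl–oxygen cleavage): hydroxide should attack the inductively activated ester carbonyl faster than the oxirane at 0 °C, the salt precipitates, and the stereocenter is untouched because enolization toward a double bond exocyclic to the oxirane is strongly disfavoured.

Step 3
Reactants: 6 potassium (2S)-oxirane-2-carboxylate; 4 henicosane-2,4-dione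
Product: 8 2-acetyl-1-[(2S)-oxiran-2-yl]icosane-1,3-dione, via (2S)-oxirane-2-carbonyl chloride 7 (not isolated)
Conditions: 6, (COCl)2 (1.0 equiv), DMF (cat.), CH2Cl2, 0 °C; then added to 4, MgCl2 (1.1 equiv), pyridine (2.2 equiv), CH2Cl2, 0 °C; cold 1 M HCl work-up, used crude
Reagents that add atoms: none
Why: Making the acid chloride from the dry salt liberates KCl instead of HCl and so spares the oxirane, C-acylation under MgCl2/pyridine soft enolization is the standard way from acyclic 1,3-diketones to triacylmethanes, and the stereocenter is retained because ketene formation from 7 would need a double bond exocyclic to the oxirane.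

Step 4
Reactants: 8 2-acetyl-1-[(2S)-oxiran-2-yl]icosane-1,3-dione
Product: 11 (S)-4-hydroxy-2-octadecanoylcyclohexane-1,3-dione (target), via open-chain dilithium dianion 9 (not isolated), via cyclised dilithium salt 10 (not isolated)
Conditions: LiN(iPr)2 (2.3 equiv), THF (0.01 M), −78 °C to 0 °C; then 1 M HCl, 0 °C
Reagents that add atoms: none
Why: Proposed new method: LiN(iPr)2 removes first the enol proton and then a proton of the acetyl CH3 (C6) of 8, and the terminal carbanion of the cross-conjugated dianion 9 attacks the unsubstituted oxirane carbon C5 from the back side (SN2), the Li+-coordinated ring oxygen leaving as the C4 alkoxide of 10, so that release of oxirane strain pays for the new C5–C6 bond. The closest known reaction types are the γ-alkylation of β-diketone and β-keto ester dianions by halides and terminal epoxides, the epoxynitrile cyclization and the opening of glycidic esters at C3 by carbon nucleophiles, whereas their combination inside a glycidoyl triketone has not been described. The cyclohexane ring closes in a 6-(enolendo) mode that is by convention 6-endo-tet at the oxirane (fused transition state), while the rival 5-(enolendo)-exo-tet attack at C4 is disfavoured because C4 lies in the nodal plane of the planar C6–C1–C2–C3 π system. No stereocenter is formed: the C4–O and C4–H bonds are untouched, so the S configuration of the glycidate is carried into the carbinol, and the neighbouring alkoxide in 10 should protect C4–H from deprotonation. The step needs C6, not the α-CH2 of the octadecanoyl chain or C4–H, as the second site of deprotonation, which the kinetic order CH3 before CH2R and the strain of an enolate exocyclic to an oxirane should provide; it also needs C- rather than O-alkylation, which is favoured by the much higher nucleophilicity of the terminal dianion carbon, the primary electrophilic carbon, low temperature and high dilution.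

Compound list
1 | pentane-2,4-dione (acetylacetone) | CC(=O)CC(C)=O | starting material
2 | 1-bromohexadecane | CCCCCCCCCCCCCCCCBr | starting material
3 | dilithium dianion of pentane-2,4-dione (terminal and central deprotonation) | [Li+].[Li+].C=C([O-])C=C(C)[O-] | intermediate
4 | henicosane-2,4-dione | CCCCCCCCCCCCCCCCCC(=O)CC(C)=O | intermediate
5 | methyl (2S)-oxirane-2-carboxylate | COC(=O)[C@@H]1CO1 | starting material
6 | potassium (2S)-oxirane-2-carboxylate | [K+].[O-]C(=O)[C@@H]1CO1 | intermediate
7 | (2S)-oxirane-2-carbonyl chloride | ClC(=O)[C@@H]1CO1 | intermediate
8 | 2-acetyl-1-[(2S)-oxiran-2-yl]icosane-1,3-dione (enol form) | CCCCCCCCCCCCCCCCCC(=O)C(=C(C)O)C(=O)[C@@H]1CO1 | intermediate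
9 | dilithium dienediolate of 8 (enol OH and acetyl CH3 deprotonated) | [Li+].[Li+].CCCCCCCCCCCCCCCCCC([O-])=C(C(=C)[O-])C(=O)[C@@H]1CO1 | intermediate
10 | dilithium salt of the target (C4 alkoxide and ring enolate) | [Li+].[Li+].CCCCCCCCCCCCCCCCCC(=O)C1=C([O-])CC[C@H]([O-])C1=O | intermediate
11 | (S)-4-hydroxy-2-octadecanoylcyclohexane-1,3-dione, drawn as (6S)-3,6-dihydroxy-2-octadecanoylcyclohex-2-en-1-one | CCCCCCCCCCCCCCCCCC(=O)C1=C(O)CC[C@H](O)C1=O | target

Total step count: 4. Longest linear sequence: 3 steps (1, 3, 4 or 2, 3, 4).

Steps most likely to fail

Step 4. The fused-mode oxirane opening may be slower than three competing processes. These are O-alkylation by an enolate oxygen at C4 or C5, second deprotonation at the α-CH2 of the octadecanoyl chain followed by closure through that carbon, and intermolecular opening.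

The fallback sets out from 8. The oxirane is opened at C5 with TBSCl/NaI in MeCN (silyl-assisted iodide opening). This should give (2R)-4-acetyl-2-[(tert-butyldimethylsilyl)oxy]-1-iododocosane-3,5-dione F1. Treatment with LiN(iPr)2 (2.2 equiv, THF, −78 °C to 0 °C) then forms the same C5–C6 bond by an ordinary 6-(enolendo)-exo-tet displacement of a primary iodide, the classical γ-alkylation of a 1,3-dicarbonyl dianion. The product is (S)-4-[(tert-butyldimethylsilyl)oxy]-2-octadecanoylcyclohexane-1,3-dione F2. HF·pyridine in THF removes the silyl group, and the route is rejoined at 11.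

Step 3. Three things may go wrong: chloride opening of the oxirane under MgCl2 activation, O-acylation in place of C-acylation, and retro-Claisen loss of an acyl group during work-up.

The fallback sets out from 4 and 7. Without any magnesium salt, Et3N in CH2Cl2 at −20 °C should give O-acylation to the enol ester (2Z)-4-oxohenicos-2-en-2-yl (2S)-oxirane-2-carboxylate F3. Catalytic 4-(dimethylamino)pyridine with Et3N in MeCN then moves the acyl group from oxygen to carbon, the 1,3-O-to-C acyl shift used for 2-acyl-1,3-diones. The fallback comes back at 8.

Step 2. Hydroxide or ethoxide may open the oxirane, and water carried in the hygroscopic salt would hydrolyse the acid chloride in the next step.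

The fallback sets out from 5 and bypasses 6 and 7. Purchased nonadecan-2-one F4 is deprotonated at its methyl group (LiN(iPr)2, 2.2 equiv, THF, −78 °C). It is then acylated by ester 5 in a crossed Claisen condensation to 1-[(2S)-oxiran-2-yl]icosane-1,3-dione F5. The central carbon of F5 is C-acetylated (AcCl, MgCl2, pyridine, CH2Cl2, 0 °C), which rejoins the route at 8.

Further compounds
F1 | step 4 | (2R)-4-acetyl-2-[(tert-butyldimethylsilyl)oxy]-1-iododocosane-3,5-dione (enol form) | CCCCCCCCCCCCCCCCCC(=O)C(=C(C)O)C(=O)[C@@H](O[Si](C)(C)C(C)(C)C)CI
F2 | step 4 | (S)-4-[(tert-butyldimethylsilyl)oxy]-2-octadecanoylcyclohexane-1,3-dione (enol form) | CCCCCCCCCCCCCCCCCC(=O)C1=C(O)CC[C@H](O[Si](C)(C)C(C)(C)C)C1=O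
F3 | step 3 | (2Z)-4-oxohenicos-2-en-2-yl (2S)-oxirane-2-carboxylate | CCCCCCCCCCCCCCCCCC(=O)/C=C(/C)OC(=O)[C@@H]1CO1
F4 | step 2 | nonadecan-2-one (purchased) | CCCCCCCCCCCCCCCCCC(C)=O
F5 | step 2 | 1-[(2S)-oxiran-2-yl]icosane-1,3-dione | CCCCCCCCCCCCCCCCCC(=O)CC(=O)[C@@H]1CO1
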